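**Plan**

- Retrosynthesis first removes the two pyrrole bromines (C2–Br, C3–Br), restores the N-sulfonyl group, returns the C2=C3 double bond to the indoline level and replaces C7–Br by C7–SiMe3.
- The benzo ring C3a–C4–C5–C6–C7–C7a carries hydrogen at C4, C5 and C6, nitrogen on C7a and its only substituent on C7. It is therefore cut at C3a–C7a, C4–C5 and C6–C7 into three alkynes: an ynamide (C7a≡C7, silicon on C7 as a stand-in for bromine), a tethered terminal alkyne (C3a≡C4) and acetylene (C5≡C6).
- Forward, N-sulfonylation and N-alkynylation join the chain; one rhodium-catalysed [2+2+2] cyclotrimerization then closes the five-membered nitrogen ring and the benzene ring together.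
- Silicon is exchanged for bromine at C7, the indoline is dehydrogenated, the sulfonyl group is removed, and C3 and C2 are brominated last.
- The target is achiral; no stereocentre has to be set.

Key step: step 3

Assumption: phenyl[(trimethylsilyl)ethynyl]iodonium triflate 4 is treated as a purchasable reagent; the other starting materials (1, 2, 7) are bulk chemicals.

**Step 1**
Reactants: 1 but-3-yn-1-amine; 2 4-methylbenzenesulfonyl chloride
Product: 3 N-(but-3-yn-1-yl)-4-methylbenzenesulfonamide
Conditions: Et3N (1.5 equiv), CH2Cl2, 0 °C to rt
Reagents that add atoms: none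
Why: N-Sulfonylation of a primary amine by a sulfonyl chloride with an amine base is routine and leaves the terminal alkyne untouched.

**Step 2**
Reactants: 3 N-(but-3-yn-1-yl)-4-methylbenzenesulfonamide; 4 phenyl[(trimethylsilyl)ethynyl]iodonium trifluoromethanesulfonate
Product: 6 N-(but-3-yn-1-yl)-4-methyl-N-[(trimethylsilyl)ethynyl]benzenesulfonamide, via potassium N-(but-3-yn-1-yl)-4-methylbenzenesulfonamidate 5 (not isolated)
Conditions: KN(SiMe3)2 (1.0 equiv), toluene, 0 °C; then 4 (1.2 equiv), 0 °C to rt
Reagents that add atoms: none
Why: The sulfonamide N–H is far more acidic than the alkyne C–H, so one equivalent of base gives only the N-anion, which adds to the β-carbon of the alkynyliodonium salt; loss of iodobenzene and a 1,2-shift in the resulting alkylidene carbene give the ynamide (N-alkynylation of a sulfonamide with an alkynyliodonium salt), and the absence of copper avoids Cadiot–Chodkiewicz coupling at the free alkyne.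

**Step 3**
Reactants: 6 N-(but-3-yn-1-yl)-4-methyl-N-[(trimethylsilyl)ethynyl]benzenesulfonamide; 7 acetylene
Product: 8 1-tosyl-7-(trimethylsilyl)indoline
Conditions: RhCl(PPh3)3 (5 mol %), acetylene (1 atm), toluene, 20 to 40 °C, slow addition of 6
Reagents that add atoms: none
Why: Two phosphines on RhCl(PPh3)3 are displaced by the ynamide and the tethered terminal alkyne of 6, and oxidative coupling on monovalent rhodium gives a trivalent rhodacyclopentadiene in which the new C3a–C7a bond has closed the five-membered nitrogen ring (metal-templated oxidative cyclization of a 1,6-diyne). Acetylene then inserts into a Rh–C bond and reductive elimination forms C4–C5 and C6–C7, which closes the benzene ring and returns the catalyst. The closest known reaction type is the rhodium-catalysed [2+2+2] cross-cyclotrimerization of N-sulfonyl ynamide-tethered 1,6-diynes with monoalkynes to indolines, which should run near ambient temperature because the donor nitrogen makes the ynamide a willing partner for the metal. No stereocentre is formed. The step needs cross- rather than homo-trimerization and a single position for silicon: the three-atom tether makes the diyne coupling intramolecular and faster than any intermolecular pairing, acetylene is held in large excess over slowly added 6 so that the rhodacycle is intercepted by acetylene and not by a second diyne, and silicon can only end up on the carbon bonded to C7a because that bond is the ynamide triple bond itself. Acetylene is symmetric, so its insertion raises no regiochemical choice.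

**Step 4**
Reactants: 8 1-tosyl-7-(trimethylsilyl)indoline
Product: 9 7-bromo-1-tosylindoline
Conditions: Br2 (1.05 equiv), CH2Cl2, −78 to 0 °C, dark; aq Na2S2O3 quench
Reagents that add atoms: bromine, BrBr
Why: Bromine attacks the silicon-bearing C7 in an ipso electrophilic substitution (bromodesilylation of an aryl silane) whose arenium ion is stabilised by the β-silicon effect and the ortho nitrogen, and loss of Me3SiBr without release of HBr should outpace bromination of the C5–H position at low temperature with one equivalent.

**Step 5**
Reactants: 9 7-bromo-1-tosylindoline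
Product: 10 7-bromo-1-tosyl-1H-indole
Conditions: Mn(OAc)3·2H2O (3 equiv), AcOH, 80 °C
Reagents that add atoms: none
Why: Manganese triacetate should remove two electrons and two protons from C3 and C2 by way of the benzylic radical and cation (oxidative dehydrogenation of an N-sulfonylindoline to the N-sulfonylindole), a one-electron oxidant chosen because hydride abstraction by quinones is slow on this sulfonamide-deactivated ring, and neither the aryl bromide nor the electron-poor tolyl methyl group should react.

**Step 6**
Reactants: 10 7-bromo-1-tosyl-1H-indole
Product: 11 7-bromo-1H-indole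
Conditions: Cs2CO3 (3 equiv), THF/MeOH (2:1), rt to 50 °C
Reagents that add atoms: none
Why: Methoxide formed from Cs2CO3 and methanol attacks the sulfonyl sulfur and expels the indolide, a good leaving group that the 7-bromo substituent improves further (nucleophilic N-desulfonylation of an N-sulfonylindole), while the aryl bromide is inert.

**Step 7**
Reactants: 11 7-bromo-1H-indole
Product: 13 2,3,7-tribromo-1H-indole, via 3,7-dibromo-1H-indole 12 (not isolated)
Conditions: NBS (2.05 equiv), SiO2, CH2Cl2, 0 °C to rt, dark
Reagents that add atoms: N-bromosuccinimide, O=C1CCC(=O)N1Br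
Why: Electrophilic bromination of the indole takes C3 first and then C2 of the 3-bromoindole (attack at C3 and 1,2-bromine shift), while the 7-bromo substituent deactivates the benzo ring so that two equivalents should stop at the tribromide (NBS halogenation of indoles); the product is to be kept cold, dark and free of acid.

**Compound list**

1 | but-3-yn-1-amine | C#CCCN | starting material
2 | 4-methylbenzenesulfonyl chloride | Cc1ccc(S(=O)(=O)Cl)cc1 | starting material
3 | N-(but-3-yn-1-yl)-4-methylbenzenesulfonamide | C#CCCNS(=O)(=O)c1ccc(C)cc1 | intermediate
4 | phenyl[(trimethylsilyl)ethynyl]iodonium trifluoromethanesulfonate | C[Si](C)(C)C#C[I+]c1ccccc1.[O-]S(=O)(=O)C(F)(F)F | starting material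
5 | potassium N-(but-3-yn-1-yl)-4-methylbenzenesulfonamidate | C#CCC[N-]S(=O)(=O)c1ccc(C)cc1.[K+] | intermediate
6 | N-(but-3-yn-1-yl)-4-methyl-N-[(trimethylsilyl)ethynyl]benzenesulfonamide | C#CCCN(C#C[Si](C)(C)C)S(=O)(=O)c1ccc(C)cc1 | intermediate
7 | acetylene | C#C | starting material
8 | 1-tosyl-7-(trimethylsilyl)indoline | C[Si](C)(C)c1cccc2c1N(S(=O)(=O)c1ccc(C)cc1)CC2 | intermediate
9 | 7-bromo-1-tosylindoline | Brc1cccc2c1N(S(=O)(=O)c1ccc(C)cc1)CC2 | intermediate
10 | 7-bromo-1-tosyl-1H-indole | Cc1ccc(S(=O)(=O)n2ccc3cccc(Br)c32)cc1 | intermediate
11 | 7-bromo-1H-indole | Brc1cccc2cc[nH]c12 | intermediate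
12 | 3,7-dibromo-1H-indole | Brc1c[nH]c2c(Br)cccc12 | intermediate
13 | 2,3,7-tribromo-1H-indole | Brc1[nH]c2c(Br)cccc2c1Br | target

Total steps: 7. Longest linear sequence: 7 steps (1 to 13).

**Steps most likely to fail**

Step 4. Electrophilic attack at the C5–H position para to nitrogen could compete with ipso attack at C7, and a second bromination could follow. The fallback sets out from 8 and returns at 9 by way of boron, which touches only the C–Si bond. BBr3 in CH2Cl2 (−78 °C to rt) should effect ipso borodesilylation to 7-(dibromoboryl)-1-tosylindoline F1. This is not isolated but treated with pinacol and Et3N to give 7-(4,4,5,5-tetramethyl-1,3,2-dioxaborolan-2-yl)-1-tosylindoline F2. Bromodeboronation with CuBr2 (3 equiv) in MeOH/H2O at 80 °C then gives 9 without exposing the ring to a free bromine electrophile.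

Step 7. The free indole may be brominated a third time on the benzo ring, the electron-rich dihalopyrrole ring may be oxidised by traces of water, and the N–H tribromide may decompose under the acid formed during the reaction. The fallback sets out from 10 and returns at 13, keeping the sulfonyl group until the end. Br2 in CH2Cl2 at rt should brominate C3 to give 3,7-dibromo-1-tosyl-1H-indole F3. LiN(iPr)2 in THF at −78 °C then removes the C2 proton, which the sulfonyl group acidifies, to give 3,7-dibromo-2-lithio-1-tosyl-1H-indole F4. Quenching with 1,2-dibromo-1,1,2,2-tetrachloroethane gives 2,3,7-tribromo-1-tosyl-1H-indole F5. Cs2CO3 in THF/MeOH at rt then releases 13 under mild basic conditions in the last operation.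

Step 3. The diyne may oligomerise through its terminal alkyne, or oxidative coupling may stall at the silyl-capped ynamide terminus, so that acetylene is consumed only as benzene. The fallback sets out from 3 and returns at 8; it builds the benzene ring by a metal-free intramolecular [4+2] cycloaddition that needs no third component. Sonogashira coupling of 3 with vinyl bromide (PdCl2(PPh3)2, CuI, Et3N, THF, rt) gives N-(hex-5-en-3-yn-1-yl)-4-methylbenzenesulfonamide F6. KN(SiMe3)2 in toluene converts it into potassium N-(hex-5-en-3-yn-1-yl)-4-methylbenzenesulfonamidate F7, which is alkynylated with 4 to N-(hex-5-en-3-yn-1-yl)-4-methyl-N-[(trimethylsilyl)ethynyl]benzenesulfonamide F8. Heating F8 in toluene at 180 °C with BHT should bring the conjugated enyne (four-carbon partner) and the ynamide (two-carbon partner) together; hydrogen shift then aromatises the adduct to 8, with silicon again fixed on C7.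

**Further compounds**

F1 | step 4 | 7-(dibromoboryl)-1-tosylindoline | BrB(Br)c1cccc2c1N(S(=O)(=O)c1ccc(C)cc1)CC2
F2 | step 4 | 7-(4,4,5,5-tetramethyl-1,3,2-dioxaborolan-2-yl)-1-tosylindoline | CC1(C)OB(OC1(C)C)c1cccc2c1N(S(=O)(=O)c1ccc(C)cc1)CC2
F3 | step 7 | 3,7-dibromo-1-tosyl-1H-indole | Cc1ccc(S(=O)(=O)n2cc(Br)c3cccc(Br)c32)cc1
F4 | step 7 | 3,7-dibromo-2-lithio-1-tosyl-1H-indole | [Li]c1c(Br)c2cccc(Br)c2n1S(=O)(=O)c1ccc(C)cc1
F5 | step 7 | 2,3,7-tribromo-1-tosyl-1H-indole | Cc1ccc(S(=O)(=O)n2c(Br)c(Br)c3cccc(Br)c32)cc1
F6 | step 3 | N-(hex-5-en-3-yn-1-yl)-4-methylbenzenesulfonamide | C=CC#CCCNS(=O)(=O)c1ccc(C)cc1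
F7 | step 3 | potassium N-(hex-5-en-3-yn-1-yl)-4-methylbenzenesulfonamidate | C=CC#CCC[N-]S(=O)(=O)c1ccc(C)cc1.[K+]
F8 | step 3 | N-(hex-5-en-3-yn-1-yl)-4-methyl-N-[(trimethylsilyl)ethynyl]benzenesulfonamide | C=CC#CCCN(C#C[Si](C)(C)C)S(=O)(=O)c1ccc(C)cc1
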